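The oxolane ring O1–C2–C3–C4–C5 is disconnected at C2–C3 and O1–C5, which leads back to two simple partners: the non-enolisable aryl aldehyde O-benzylvanillin and the γ-oxygenated enal (E)-4-benzyloxybut-2-enal. A chiral carbene turns the enal into a homoenolate whose β-carbon adds to the aldehyde; lactonisation follows, so a single operation forms both bonds, closes the ring and sets the cis pair C2(aryl, ring A)/C3(CH2O arm), the sterically hardest relationship of the target. The lactone carbonyl is the future C5. C4 is then set by convex-face protonation, C5 by trans arylation (ring B) of the lactol acetate, and one hydrogenolysis frees all four hydroxyls.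

Key step: step 2

Remark 1 (numbering): positions are given in target numbering, O1, C2 (ring A, from 4), C3, C4, C5 (ring B, from 15); lactones are named as oxolan-2-ones, whose C5, C4, C3 and C2 are target C2, C3, C4 and C5.
Remark 2 (catalyst): the sense of induction of the aminoindanol-derived N-mesityl triazolium salt cannot be assigned with certainty for this substrate pair; it is assumed that one of its two commercial antipodes gives (4S,5S)-5, and that antipode is used.
Remark 3 (precursor design): both partners carry benzyl ethers (benzyloxide is a poor γ-leaving group on 3, and all four ethers fall in one final step), 3 is made in one step by cross-metathesis, and 4 is used in excess while 3 is added slowly.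
Remark 4 (auxiliary fallback): for the MgCl2-catalysed anti-aldol the chelated (Z)-enolate is assumed to react on the face away from the benzyl group of the auxiliary; if the sense were opposite, the (R)-auxiliary would be used.

Step 1
Reactants: 1 allyl benzyl ether; 2 (E)-but-2-enal (crotonaldehyde)
Product: 3 (E)-4-benzyloxybut-2-enal
Conditions: 2 (4 equiv), second-generation Grubbs catalyst RuCl2(=CHPh)(PCy3)(H2IMes) (2 mol%), CH2Cl2, 40 °C
Reagents that add atoms: none
Why: Olefin cross-metathesis of a terminal allyl ether with an excess of an electron-poor enal favours the cross product and the (E)-alkene, and loss of volatile propene drives it forward.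

Step 2
Reactants: 3 (E)-4-benzyloxybut-2-enal; 4 O-benzylvanillin (4-benzyloxy-3-methoxybenzaldehyde)
Product: 5 (4S,5S)-5-(4-benzyloxy-3-methoxyphenyl)-4-(benzyloxymethyl)oxolan-2-one (cis)
Conditions: aminoindanol-derived N-mesityl triazolium tetrafluoroborate (10 mol%), DBU (10 mol%), Ti(OiPr)4 (20 mol%), iPrOH (20 mol%), CH2Cl2, 23 °C; 3 added slowly to 4 (2 equiv)
Reagents that add atoms: none
Why: The carbene freed from the triazolium by DBU adds to the formyl carbon of 3 and proton transfer gives the extended Breslow intermediate (a homoenolate), whose β-carbon attacks the carbonyl carbon of Ti-bound 4 and forms the future C2–C3 bond; tautomerisation to the acyl azolium and acylation of the new alkoxide then form O1–C5 and release the carbene. The closest known reaction is the carbene-catalysed homoenolate annulation of enals with aryl aldehydes to cis-γ-butyrolactones, here in its cooperative carbene/Lewis acid form. The single ring closes by 5-exo-trig attack of the alkoxide oxygen on the acyl azolium carbonyl. Both new stereocentres (lactone C5 and C4, later C2 and C3) arise in the C–C bond-forming event: the Ti(OiPr)4-organised, compact transition state should put aryl and CH2OBn cis, and the aminoindanol backbone with its N-mesityl group blocks one face of the homoenolate, so the catalyst antipode fixes the absolute sense. The step needs cis diastereoselectivity, enantioselectivity and cross- over self-annulation; in the substrates these rest on the (E)-geometry of 3, on 4 being non-enolisable and used in excess while 3 is added slowly, and on benzyloxide being too poor a leaving group for γ-elimination from the homoenolate.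

Step 3
Reactants: 5 (4S,5S)-5-(4-benzyloxy-3-methoxyphenyl)-4-(benzyloxymethyl)oxolan-2-one
Product: 8 (4S,5S)-5-(4-benzyloxy-3-methoxyphenyl)-4-(benzyloxymethyl)-3-methylideneoxolan-2-one, via Mannich base 6 (not isolated), via trimethylammonium iodide 7 (not isolated)
Conditions: LiN(SiMe3)2, THF, −78 °C; CH2=NMe2+ I−, −78 → 23 °C; MeI, 23 °C; aq NaHCO3, 23 °C
Reagents that add atoms: Eschenmoser's salt (N,N-dimethylmethyleneiminium iodide), C=[N+](C)C.[I-]
Why: A Mannich reaction of the lithium enolate with the iminium salt, N-methylation and E1cB (Hofmann-type) elimination under bicarbonate install the exocyclic methylene; the transient C3 centre of 6 is destroyed, the centres at lactone C4 and C5 are not acidic under these conditions, and the mild base avoids migration of the alkene into the ring.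

Step 4
Reactants: 8 (4S,5S)-5-(4-benzyloxy-3-methoxyphenyl)-4-(benzyloxymethyl)-3-methylideneoxolan-2-one
Product: 10 (3R,4S,5S)-5-(4-benzyloxy-3-methoxyphenyl)-4-(benzyloxymethyl)-3-(hydroxymethyl)oxolan-2-one (all-cis), via pinacol boronate 9 (not isolated)
Conditions: CuCl (5 mol%), DPEphos (5 mol%), NaOtBu (10 mol%), B2pin2, MeOH (2 equiv), THF, 0 °C; then NaBO3·4H2O, THF/H2O, 23 °C
Reagents that add atoms: sodium perborate tetrahydrate (dimeric peroxoborate anion shown), O[B-]1(O)OO[B-](O)(O)OO1.[Na+].[Na+]
Why: Copper-catalysed conjugate borylation (1,4-addition of a boryl–copper species to the α-methylene lactone) gives a copper enolate that MeOH should protonate kinetically on the convex face, anti to the cis CH2OBn and aryl groups at lactone C4 and C5, so the new centre (target C4) carries its CH2B arm cis to both; perborate oxidation of the C–B bond with retention then gives the alcohol under conditions mild enough to spare the α-centre.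

Step 5
Reactants: 10 (3R,4S,5S)-5-(4-benzyloxy-3-methoxyphenyl)-4-(benzyloxymethyl)-3-(hydroxymethyl)oxolan-2-one
Product: 11 (3R,4S,5S)-5-(4-benzyloxy-3-methoxyphenyl)-3,4-bis(benzyloxymethyl)oxolan-2-one (all-cis)
Conditions: BnOC(=NH)CCl3, TfOH (cat.), CH2Cl2/cyclohexane, 0 °C
Reagents that add atoms: benzyl 2,2,2-trichloroacetimidate, ClC(Cl)(Cl)C(=N)OCc1ccccc1
Why: Acid-catalysed O-benzylation with the trichloroacetimidate (benzyl cation transfer) avoids base altogether, so the epimerisable all-cis α-centre and the lactone are untouched.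

Step 6
Reactants: 11 (3R,4S,5S)-5-(4-benzyloxy-3-methoxyphenyl)-3,4-bis(benzyloxymethyl)oxolan-2-one
Product: 13 (3R,4S,5S)-5-(4-benzyloxy-3-methoxyphenyl)-3,4-bis(benzyloxymethyl)oxolan-2-yl acetate (anomeric mixture), via aluminium lactolate 12 (not isolated)
Conditions: iBu2AlH, CH2Cl2, −78 °C; then pyridine, DMAP, Ac2O, −78 → 0 °C
Reagents that add atoms: acetic anhydride, CC(=O)OC(C)=O
Why: Reductive acetylation: iBu2AlH adds once to the lactone at −78 °C and the stable tetrahedral aluminium lactolate is acetylated in situ, so the ring never opens to the epimerisable hydroxy aldehyde; the anomeric centre is a mixture that is lost in step 8.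

Step 7
Reactants: 14 4-bromo-2-methoxyphenol
Product: 15 1-benzyloxy-4-bromo-2-methoxybenzene
Conditions: BnBr, K2CO3, DMF, 23 °C
Reagents that add atoms: benzyl bromide, BrCc1ccccc1
Why: Williamson ether synthesis on a phenoxide with a reactive benzylic bromide.

Step 8
Reactants: 13 (3R,4S,5S)-5-(4-benzyloxy-3-methoxyphenyl)-3,4-bis(benzyloxymethyl)oxolan-2-yl acetate; 15 1-benzyloxy-4-bromo-2-methoxybenzene
Product: 18 (2S,3S,4R,5S)-2,5-bis(4-benzyloxy-3-methoxyphenyl)-3,4-bis(benzyloxymethyl)oxolane, via aryl Grignard reagent 16 (not isolated), via arylzinc bromide 17 (not isolated)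
Conditions: 15, Mg, THF, 40 °C; ZnBr2, THF, 0 °C; then 13, BF3·OEt2, CH2Cl2, −78 → −40 °C
Reagents that add atoms: none
Why: Magnesium insertion and transmetalation to zinc give a mild aryl nucleophile, and BF3·OEt2 ionises the anomeric acetate to a five-membered oxocarbenium ion (C-glycosylation-type substitution of a lactol acetate) whose lower face carries the C2 aryl, C3 and C4 arms, so the aryl group should enter from the open face and make the new C5 centre trans to C4 and to C2; the low temperature keeps the benzylic C2–O1 bond intact.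

Step 9
Reactants: 18 (2S,3S,4R,5S)-2,5-bis(4-benzyloxy-3-methoxyphenyl)-3,4-bis(benzyloxymethyl)oxolane
Product: 19 [(2S,3S,4R,5S)-2,5-bis(4-hydroxy-3-methoxyphenyl)oxolane-3,4-diyl]dimethanol (target)
Conditions: H2 (1 atm), Pd/C, EtOAc/MeOH, 23 °C
Reagents that add atoms: none
Why: Catalytic hydrogenolysis cleaves the four O-benzyl ethers under neutral conditions and is stopped at full debenzylation, before the slower cleavage of the benzylic ring C–O bonds; no stereocentre is touched.

Compound list
1 | allyl benzyl ether | C=CCOCc1ccccc1 | starting material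
2 | (E)-but-2-enal (crotonaldehyde) | C/C=C/C=O | starting material
3 | (E)-4-benzyloxybut-2-enal | O=C/C=C/COCc1ccccc1 | intermediate
4 | O-benzylvanillin (4-benzyloxy-3-methoxybenzaldehyde) | COc1cc(C=O)ccc1OCc1ccccc1 | starting material
5 | (4S,5S)-5-(4-benzyloxy-3-methoxyphenyl)-4-(benzyloxymethyl)oxolan-2-one, cis | COc1cc([C@H]2OC(=O)C[C@H]2COCc2ccccc2)ccc1OCc1ccccc1 | intermediate
6 | (3S,4S,5S)-5-(4-benzyloxy-3-methoxyphenyl)-4-(benzyloxymethyl)-3-[(dimethylamino)methyl]oxolan-2-one, 3,4-trans major epimer, formed in situ | COc1cc([C@H]2OC(=O)[C@H](CN(C)C)[C@H]2COCc2ccccc2)ccc1OCc1ccccc1 | intermediate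
7 | trimethylammonium iodide of 6 (N-methylated Mannich base), formed in situ | COc1cc([C@H]2OC(=O)[C@H](C[N+](C)(C)C)[C@H]2COCc2ccccc2)ccc1OCc1ccccc1.[I-] | intermediate
8 | (4S,5S)-5-(4-benzyloxy-3-methoxyphenyl)-4-(benzyloxymethyl)-3-methylideneoxolan-2-one | COc1cc([C@H]2OC(=O)C(=C)[C@H]2COCc2ccccc2)ccc1OCc1ccccc1 | intermediate
9 | (3S,4S,5S)-5-(4-benzyloxy-3-methoxyphenyl)-4-(benzyloxymethyl)-3-[(4,4,5,5-tetramethyl-1,3,2-dioxaborolan-2-yl)methyl]oxolan-2-one, all-cis, formed in situ | COc1cc([C@H]2OC(=O)[C@@H](CB3OC(C)(C)C(C)(C)O3)[C@H]2COCc2ccccc2)ccc1OCc1ccccc1 | intermediate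
10 | (3R,4S,5S)-5-(4-benzyloxy-3-methoxyphenyl)-4-(benzyloxymethyl)-3-(hydroxymethyl)oxolan-2-one, all-cis | COc1cc([C@H]2OC(=O)[C@@H](CO)[C@H]2COCc2ccccc2)ccc1OCc1ccccc1 | intermediate
11 | (3R,4S,5S)-5-(4-benzyloxy-3-methoxyphenyl)-3,4-bis(benzyloxymethyl)oxolan-2-one, all-cis | COc1cc([C@H]2OC(=O)[C@@H](COCc3ccccc3)[C@H]2COCc2ccccc2)ccc1OCc1ccccc1 | intermediate
12 | diisobutylaluminium alkoxide of the lactol from 11 (anomeric mixture), formed in situ | COc1cc([C@H]2OC(O[Al](CC(C)C)CC(C)C)[C@@H](COCc3ccccc3)[C@H]2COCc2ccccc2)ccc1OCc1ccccc1 | intermediate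
13 | (3R,4S,5S)-5-(4-benzyloxy-3-methoxyphenyl)-3,4-bis(benzyloxymethyl)oxolan-2-yl acetate (anomeric mixture) | COc1cc([C@H]2OC(OC(C)=O)[C@@H](COCc3ccccc3)[C@H]2COCc2ccccc2)ccc1OCc1ccccc1 | intermediate
14 | 4-bromo-2-methoxyphenol | COc1cc(Br)ccc1O | starting material
15 | 1-benzyloxy-4-bromo-2-methoxybenzene | COc1cc(Br)ccc1OCc1ccccc1 | intermediate
16 | (4-benzyloxy-3-methoxyphenyl)magnesium bromide, formed in situ | COc1cc([Mg]Br)ccc1OCc1ccccc1 | intermediate
17 | (4-benzyloxy-3-methoxyphenyl)zinc bromide, formed in situ | COc1cc([Zn]Br)ccc1OCc1ccccc1 | intermediate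
18 | (2S,3S,4R,5S)-2,5-bis(4-benzyloxy-3-methoxyphenyl)-3,4-bis(benzyloxymethyl)oxolane (2,3-cis, 3,4-cis, 4,5-trans) | COc1cc([C@H]2O[C@H](c3ccc(OCc4ccccc4)c(OC)c3)[C@@H](COCc3ccccc3)[C@H]2COCc2ccccc2)ccc1OCc1ccccc1 | intermediate
19 | [(2S,3S,4R,5S)-2,5-bis(4-hydroxy-3-methoxyphenyl)oxolane-3,4-diyl]dimethanol (2,3-cis, 3,4-cis, 4,5-trans) | COc1cc([C@H]2O[C@H](c3ccc(O)c(OC)c3)[C@@H](CO)[C@H]2CO)ccc1O | target

Total step count: 9. Longest linear sequence: 8 (steps 1–6, 8 and 9; step 7 is a one-step side branch).

Steps most likely to fail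

Step 2. The process at risk is face discrimination in the C–C bond-forming event (loss of enantio- or cis-selectivity), together with self-annulation of 3, because the electron-rich aldehyde 4 is a slow acceptor. The fallback sets out from 4 and comes back at 5, replacing catalyst control by an oxazolidinone auxiliary. (S)-4-Benzyloxazolidin-2-one is N-acylated with methyl 4-chloro-4-oxobutanoate (nBuLi, THF, −78 °C) to the succinate imide F1. A MgCl2-catalysed anti-aldol addition of F1 to 4 (Et3N, Me3SiCl, EtOAc, 23 °C) should give the silylated anti-aldol adduct F2. TFA in MeOH removes the silyl group, and the freed hydroxyl closes onto the methyl ester to give the cis lactone imide F3. LiOH/H2O2 (THF/H2O, 0 °C) removes the auxiliary and acidification gives the cis paraconic acid F4. BH3·SMe2 (THF, 0 °C) reduces the carboxylic acid in the presence of the lactone to the hydroxymethyl lactone F5, and benzyl trichloroacetimidate with catalytic TfOH then gives 5.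

Step 4. The process at risk is protonation of the enolate on the concave face, or equilibration of the new α-centre towards the 3,4-trans lactone by the alkoxide present. The fallback sets out from 5 and comes back at 10, bypassing steps 3 and 4. The lithium enolate of 5 (LiN(SiMe3)2, THF, −78 °C) is hydroxymethylated with gaseous monomeric formaldehyde (from cracked paraformaldehyde) to the 3,4-trans hydroxymethyl lactone F6. LiN(iPr)2 (2.2 equiv, THF, −78 °C) converts F6 into its β-oxido enolate dianion, in which the alkoxide cannot act as a leaving group. A quench at −78 °C with 2,6-di-tert-butyl-4-methylphenol, a bulky proton donor, should deliver the proton to the convex face irreversibly and give 10.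

Step 8. The process at risk is ionisation of the benzylic C2–O1 bond by the boron Lewis acid with loss of the cis C2/C3 relationship, or proton loss from the oxocarbenium ion when aryl transfer from zinc is slow. The fallback sets out from 11 and comes back at 18. Reduction of 11 with iBu2AlH (CH2Cl2, −78 °C) and aqueous work-up gives the free lactol F7. Benzenesulfinic acid with CaCl2 (CH2Cl2, 23 °C) converts it into the 2-benzenesulfonyl oxolane F8. Arylzinc bromide 17 with added ZnBr2 in THF at 23 °C then displaces the sulfinate through the same oxocarbenium ion without any boron Lewis acid. The aryl group should again enter anti to the three cis substituents to give 18.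

Further compounds
F1 | step 2 | (S)-4-benzyl-3-(4-methoxy-4-oxobutanoyl)oxazolidin-2-one | COC(=O)CCC(=O)N1C(=O)OC[C@@H]1Cc1ccccc1
F2 | step 2 | (S)-4-benzyl-3-[(2R,3S)-3-(4-benzyloxy-3-methoxyphenyl)-2-(2-methoxy-2-oxoethyl)-3-(trimethylsilyloxy)propanoyl]oxazolidin-2-one | COc1cc([C@@H](O[Si](C)(C)C)[C@@H](CC(=O)OC)C(=O)N2C(=O)OC[C@@H]2Cc2ccccc2)ccc1OCc1ccccc1
F3 | step 2 | (S)-4-benzyl-3-[(2S,3R)-2-(4-benzyloxy-3-methoxyphenyl)-5-oxooxolane-3-carbonyl]oxazolidin-2-one (cis) | COc1cc([C@H]2OC(=O)C[C@H]2C(=O)N2C(=O)OC[C@@H]2Cc2ccccc2)ccc1OCc1ccccc1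
F4 | step 2 | (2S,3R)-2-(4-benzyloxy-3-methoxyphenyl)-5-oxooxolane-3-carboxylic acid (cis) | COc1cc([C@H]2OC(=O)C[C@H]2C(=O)O)ccc1OCc1ccccc1
F5 | step 2 | (4S,5S)-5-(4-benzyloxy-3-methoxyphenyl)-4-(hydroxymethyl)oxolan-2-one (cis) | COc1cc([C@H]2OC(=O)C[C@H]2CO)ccc1OCc1ccccc1
F6 | step 4 | (3S,4S,5S)-5-(4-benzyloxy-3-methoxyphenyl)-4-(benzyloxymethyl)-3-(hydroxymethyl)oxolan-2-one (3,4-trans) | COc1cc([C@H]2OC(=O)[C@H](CO)[C@H]2COCc2ccccc2)ccc1OCc1ccccc1
F7 | step 8 | (3R,4S,5S)-5-(4-benzyloxy-3-methoxyphenyl)-3,4-bis(benzyloxymethyl)oxolan-2-ol (anomeric mixture) | COc1cc([C@H]2OC(O)[C@@H](COCc3ccccc3)[C@H]2COCc2ccccc2)ccc1OCc1ccccc1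
F8 | step 8 | (2S,3S,4R)-5-(benzenesulfonyl)-2-(4-benzyloxy-3-methoxyphenyl)-3,4-bis(benzyloxymethyl)oxolane (target numbering, mixture at C5) | COc1cc([C@H]2OC(S(=O)(=O)c3ccccc3)[C@@H](COCc3ccccc3)[C@H]2COCc2ccccc2)ccc1OCc1ccccc1
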